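**Plan**

- Oxolane atoms are named O1, C2 (carries the diene), C3 (carbinol), C4 (CH2) and C5 (carries CH3). Retrosynthesis: desilylation; cut of the central diene single bond (Suzuki–Miyaura); each alkene back to an aldehyde (chromium-mediated one-carbon olefinations); the isocoumarin back to a chlorinated orsellinate (lateral acylation, enol lactonisation); the oxolane cut at O1–C5 and C2–C3.
- Enabling feature: O1 is β to C3 along O1–C5–C4–C3, and C2, which carries O1, is α to C3. With C3 as a ketone and C2 bearing an ester, the ring is the product of an oxa-Michael addition and a Dieckmann closure. Tert-butyl glycolate supplies O1, C2 and the future diene carbon; methyl crotonate supplies C3, C4, C5 and CH3.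
- Forward order: oxolane ring first (step 1), its stereocentres fixed (step 2), the C2 ester taken to an (E)-alkenylboronate (steps 3–6). The benzopyranone is built from methyl orsellinate and taken to an (E)-iodoalkene (steps 7–12). The halves are joined and unmasked (steps 13–14).
- Stereochemistry: C5 forms racemic in step 1. Baker's yeast reduction sets C3 (S) and, by dynamic kinetic resolution of the labile C2, the cis C2/C3 relation. The (5S) diastereomer is isolated at that point and the (5R) series is discarded. Both alkene geometries come from E-selective olefinations and a stereoretentive coupling.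

Key step: step 1

Remark: tert-butyl glycolate, methyl crotonate, methyl orsellinate, ethyl diethoxyacetate and all reagents in the Conditions lines are taken as purchased.

**Route**

Step 1
Reactants: 1 tert-butyl 2-hydroxyacetate; 2 methyl (E)-but-2-enoate
Product: 4 racemic tert-butyl 5-methyl-3-oxooxolane-2-carboxylate, via oxa-Michael diester 3 (not isolated)
Conditions: KOtBu (1.05 equiv), THF, −20 → 0 °C; then cold 1 M HCl
Reagents that add atoms: none
Why: The potassium alkoxide of 1 adds to the β-carbon of 2 (oxa-Michael, making the O1–C5 bond); in the resulting diester 3 the oxygen-bearing CH2 next to the tert-butyl ester is deprotonated and attacks the methyl ester carbonyl (Dieckmann condensation, making the C2–C3 bond with loss of methoxide). The closest known reaction type is the tandem conjugate addition–Dieckmann synthesis of 3-oxo-oxolane, 3-oxothiolane and 3-oxopyrrolidine carboxylates from glycolate, thioglycolate or glycinate esters and acrylates or crotonates. The only ring closure is the Claisen step, a 5-exo-trig attack of an exocyclic ester enolate on the ester carbonyl. C5 is created in the conjugate addition without control and is racemic, and C2 is a configurationally labile β-keto ester carbon; both are settled in step 2. The step needs regioselectivity between the two possible Claisen closures: the tert-butyl ester is a poor acyl acceptor, the methyl ester a good one, and the ether oxygen acidifies the glycolate C–H, so closure from the glycolate carbon should prevail under kinetic conditions with one equivalent of base. Reversibility of the conjugate addition is harmless because the product is stored as its enolate, which drains the equilibrium.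

Step 2
Reactants: 4 racemic tert-butyl 5-methyl-3-oxooxolane-2-carboxylate
Product: 5 tert-butyl (2R,3S,5S)-3-hydroxy-5-methyloxolane-2-carboxylate
Conditions: baker's yeast (Saccharomyces cerevisiae), sucrose, H2O, 30 °C; silica gel chromatography to remove the C5 epimer
Reagents that add atoms: none
Why: Yeast ketoreductases should reduce the rapidly epimerising cyclic β-keto ester in the Prelog sense and accept only the C2 epimer that leads to the cis hydroxy ester (biocatalytic dynamic kinetic resolution, as for 2-oxocycloalkanecarboxylates and 3-oxoproline esters), so the enzyme sets C3 (S) and C2 (R), while the untouched C5 turns the two antipodes of 4 into separable diastereomers of which the (5S) one is kept.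

Step 3
Reactants: 5 tert-butyl (2R,3S,5S)-3-hydroxy-5-methyloxolane-2-carboxylate
Product: 6 tert-butyl (2R,3S,5S)-3-[(tert-butyldimethylsilyl)oxy]-5-methyloxolane-2-carboxylate
Conditions: TBSCl, imidazole, DMF, rt
Reagents that add atoms: tert-butyldimethylsilyl chloride, CC(C)(C)[Si](C)(C)Cl
Why: Silyl ether formation under imidazole catalysis protects the secondary alcohol without touching the C2 stereocentre or the tert-butyl ester.

Step 4
Reactants: 6 tert-butyl (2R,3S,5S)-3-[(tert-butyldimethylsilyl)oxy]-5-methyloxolane-2-carboxylate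
Product: 7 [(2S,3S,5S)-3-[(tert-butyldimethylsilyl)oxy]-5-methyloxolan-2-yl]methanol
Conditions: LiAlH4, THF, −20 → 0 °C
Reagents that add atoms: none
Why: Hydride reduction of the ester to the primary alcohol should leave the silyl ether and all three stereocentres untouched (the C2 descriptor changes only through ligand priorities).

Step 5
Reactants: 7 [(2S,3S,5S)-3-[(tert-butyldimethylsilyl)oxy]-5-methyloxolan-2-yl]methanol
Product: 8 (2R,3S,5S)-3-[(tert-butyldimethylsilyl)oxy]-5-methyloxolane-2-carbaldehyde
Conditions: Dess–Martin periodinane, CH2Cl2, 0 °C → rt; used at once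
Reagents that add atoms: none
Why: Dess–Martin oxidation is non-basic, so the cis α-alkoxy aldehyde should form without epimerisation at C2 or β-elimination of the silyloxy group.

Step 6
Reactants: 8 (2R,3S,5S)-3-[(tert-butyldimethylsilyl)oxy]-5-methyloxolane-2-carbaldehyde
Product: 9 tert-butyl(dimethyl){[(2S,3S,5S)-5-methyl-2-[(E)-2-(4,4,5,5-tetramethyl-1,3,2-dioxaborolan-2-yl)ethenyl]oxolan-3-yl]oxy}silane
Conditions: CrCl2, LiI, Cl2CHB(pin), THF, rt
Reagents that add atoms: 2-(dichloromethyl)-4,4,5,5-tetramethyl-1,3,2-dioxaborolane, ClC(Cl)B1OC(C)(C)C(C)(C)O1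
Why: Takai–Utimoto boryl olefination: the geminal dichromium reagent adds to the aldehyde and eliminates anti to give the (E)-alkenylboronate, under conditions mild enough to keep the C2 configuration.

Step 7
Reactants: 10 methyl 2,4-dihydroxy-6-methylbenzoate
Product: 11 methyl 3-chloro-4,6-dihydroxy-2-methylbenzoate
Conditions: SO2Cl2 (1 equiv), Et2O, 0 °C
Reagents that add atoms: sulfuryl chloride, O=S(=O)(Cl)Cl
Why: Electrophilic aromatic chlorination should take place at the ring position between the methyl group and the non-chelated hydroxyl (ortho to the free OH, para to the chelated OH), as with related orsellinaldehyde-type resorcinols, and one equivalent of reagent limits dichlorination.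

Step 8
Reactants: 11 methyl 3-chloro-4,6-dihydroxy-2-methylbenzoate
Product: 12 methyl 3-chloro-4,6-bis(methoxymethoxy)-2-methylbenzoate
Conditions: NaH, MOMCl, DMF, 0 °C → rt
Reagents that add atoms: chloromethyl methyl ether, COCCl
Why: Williamson-type O-alkylation of both phenoxides (NaH is needed for the hydrogen-bonded hydroxyl next to the ester) gives acetal ethers that tolerate the lithium amide of step 9.

Step 9
Reactants: 12 methyl 3-chloro-4,6-bis(methoxymethoxy)-2-methylbenzoate; 13 ethyl 2,2-diethoxyacetate
Product: 14 methyl 3-chloro-2-(3,3-diethoxy-2-oxopropyl)-4,6-bis(methoxymethoxy)benzoate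
Conditions: LiN(iPr)2 (2.2 equiv), THF, −78 °C; then 13, −78 °C; AcOH quench
Reagents that add atoms: none
Why: Lateral lithiation of the ortho-toluate (the benzylic anion is stabilised by the neighbouring ester) followed by Claisen-type acylation with the non-enolisable ester 13 gives the ketone, which the second equivalent of base stores as its enolate so that no second addition occurs; the aryl chloride has no ortho hydrogen, so no aryne can form.

Step 10
Reactants: 14 methyl 3-chloro-2-(3,3-diethoxy-2-oxopropyl)-4,6-bis(methoxymethoxy)benzoate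
Product: 16 5-chloro-6,8-dihydroxy-1-oxo-1H-isochromene-3-carbaldehyde, via acetal isocoumarin 15 (not isolated)
Conditions: TFA, CH2Cl2, rt; then H2O, rt
Reagents that add atoms: water, O
Why: Acid cleaves both methoxymethyl ethers and promotes enol lactonisation of the benzylic ketone onto the ester (6-exo-trig, driven by the conjugated benzopyranone), and the added water then hydrolyses the diethyl acetal to the aldehyde.

Step 11
Reactants: 16 5-chloro-6,8-dihydroxy-1-oxo-1H-isochromene-3-carbaldehyde
Product: 17 5-chloro-1-oxo-6,8-bis[(triisopropylsilyl)oxy]-1H-isochromene-3-carbaldehyde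
Conditions: iPr3SiOTf, 2,6-lutidine, CH2Cl2, 0 °C → rt
Reagents that add atoms: triisopropylsilyl trifluoromethanesulfonate, CC(C)[Si](OS(=O)(=O)C(F)(F)F)(C(C)C)C(C)C
Why: The silyl triflate silylates both phenols, including the hydrogen-bonded C8 hydroxyl, and the bulky aryl silyl ethers should survive the aqueous base of step 13 yet leave with fluoride in step 14.

Step 12
Reactants: 17 5-chloro-1-oxo-6,8-bis[(triisopropylsilyl)oxy]-1H-isochromene-3-carbaldehyde
Product: 18 5-chloro-3-[(E)-2-iodoethenyl]-6,8-bis[(triisopropylsilyl)oxy]-1H-isochromen-1-one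
Conditions: CrCl2, CHI3, THF, 0 °C → rt
Reagents that add atoms: iodoform, IC(I)I
Why: Takai iodo-olefination of the conjugated aldehyde should give the (E)-iodoalkene through anti elimination of the geminal dichromium adduct, with the lactone, the aryl chloride and the silyl ethers inert to CrCl2.

Step 13
Reactants: 9 tert-butyl(dimethyl){[(2S,3S,5S)-5-methyl-2-[(E)-2-(4,4,5,5-tetramethyl-1,3,2-dioxaborolan-2-yl)ethenyl]oxolan-3-yl]oxy}silane; 18 5-chloro-3-[(E)-2-iodoethenyl]-6,8-bis[(triisopropylsilyl)oxy]-1H-isochromen-1-one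
Product: 19 5-chloro-3-[(1E,3E)-4-[(2S,3S,5S)-3-[(tert-butyldimethylsilyl)oxy]-5-methyloxolan-2-yl]buta-1,3-dien-1-yl]-6,8-bis[(triisopropylsilyl)oxy]-1H-isochromen-1-one
Conditions: PdCl2(dppf) (5 mol %; dppf = 1,1'-bis(diphenylphosphino)ferrocene), K3PO4, THF/H2O, rt
Reagents that add atoms: none
Why: Suzuki–Miyaura coupling (oxidative addition of zerovalent palladium into the C–I bond, base-assisted transmetalation, reductive elimination) proceeds with retention at both alkenes and should give the (E,E)-diene, the aryl C–Cl bond being inert at room temperature.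

Step 14
Reactants: 19 5-chloro-3-[(1E,3E)-4-[(2S,3S,5S)-3-[(tert-butyldimethylsilyl)oxy]-5-methyloxolan-2-yl]buta-1,3-dien-1-yl]-6,8-bis[(triisopropylsilyl)oxy]-1H-isochromen-1-one
Product: 20 5-chloro-6,8-dihydroxy-3-[(1E,3E)-4-[(2S,3S,5S)-3-hydroxy-5-methyloxolan-2-yl]buta-1,3-dien-1-yl]-1H-isochromen-1-one
Conditions: Bu4NF, AcOH, THF, 0 °C → rt
Reagents that add atoms: none
Why: Fluoride-mediated desilylation removes the two aryl silyl ethers and the secondary alkyl silyl ether in one operation, and the acetic acid buffer should protect the lactone and the dienylic C2–O1 ether, so no stereocentre or alkene is affected.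

**Compound list**

1 | tert-butyl 2-hydroxyacetate | CC(C)(C)OC(=O)CO | starting material
2 | methyl (E)-but-2-enoate | C/C=C/C(=O)OC | starting material
3 | tert-butyl 2-[(4-methoxy-4-oxobutan-2-yl)oxy]acetate (racemic; oxa-Michael diester) | COC(=O)CC(C)OCC(=O)OC(C)(C)C | intermediate
4 | tert-butyl 5-methyl-3-oxooxolane-2-carboxylate (racemic at C5, C2 labile) | CC1CC(=O)C(C(=O)OC(C)(C)C)O1 | intermediate
5 | tert-butyl (2R,3S,5S)-3-hydroxy-5-methyloxolane-2-carboxylate | C[C@H]1C[C@H](O)[C@H](C(=O)OC(C)(C)C)O1 | intermediate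
6 | tert-butyl (2R,3S,5S)-3-[(tert-butyldimethylsilyl)oxy]-5-methyloxolane-2-carboxylate | C[C@H]1C[C@H](O[Si](C)(C)C(C)(C)C)[C@H](C(=O)OC(C)(C)C)O1 | intermediate
7 | [(2S,3S,5S)-3-[(tert-butyldimethylsilyl)oxy]-5-methyloxolan-2-yl]methanol | C[C@H]1C[C@H](O[Si](C)(C)C(C)(C)C)[C@H](CO)O1 | intermediate
8 | (2R,3S,5S)-3-[(tert-butyldimethylsilyl)oxy]-5-methyloxolane-2-carbaldehyde | C[C@H]1C[C@H](O[Si](C)(C)C(C)(C)C)[C@H](C=O)O1 | intermediate
9 | tert-butyl(dimethyl){[(2S,3S,5S)-5-methyl-2-[(E)-2-(4,4,5,5-tetramethyl-1,3,2-dioxaborolan-2-yl)ethenyl]oxolan-3-yl]oxy}silane | C[C@H]1C[C@H](O[Si](C)(C)C(C)(C)C)[C@H](/C=C/B2OC(C)(C)C(C)(C)O2)O1 | intermediate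
10 | methyl 2,4-dihydroxy-6-methylbenzoate (methyl orsellinate) | COC(=O)c1c(C)cc(O)cc1O | starting material
11 | methyl 3-chloro-4,6-dihydroxy-2-methylbenzoate | COC(=O)c1c(C)c(Cl)c(O)cc1O | intermediate
12 | methyl 3-chloro-4,6-bis(methoxymethoxy)-2-methylbenzoate | COCOc1cc(OCOC)c(Cl)c(C)c1C(=O)OC | intermediate
13 | ethyl 2,2-diethoxyacetate | CCOC(OCC)C(=O)OCC | starting material
14 | methyl 3-chloro-2-(3,3-diethoxy-2-oxopropyl)-4,6-bis(methoxymethoxy)benzoate | CCOC(OCC)C(=O)Cc1c(Cl)c(OCOC)cc(OCOC)c1C(=O)OC | intermediate
15 | 5-chloro-3-(diethoxymethyl)-6,8-dihydroxy-1H-isochromen-1-one (acetal isocoumarin) | CCOC(OCC)c1cc2c(Cl)c(O)cc(O)c2c(=O)o1 | intermediate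
16 | 5-chloro-6,8-dihydroxy-1-oxo-1H-isochromene-3-carbaldehyde | O=Cc1cc2c(Cl)c(O)cc(O)c2c(=O)o1 | intermediate
17 | 5-chloro-1-oxo-6,8-bis[(triisopropylsilyl)oxy]-1H-isochromene-3-carbaldehyde | O=Cc1cc2c(Cl)c(O[Si](C(C)C)(C(C)C)C(C)C)cc(O[Si](C(C)C)(C(C)C)C(C)C)c2c(=O)o1 | intermediate
18 | 5-chloro-3-[(E)-2-iodoethenyl]-6,8-bis[(triisopropylsilyl)oxy]-1H-isochromen-1-one | I/C=C/c1cc2c(Cl)c(O[Si](C(C)C)(C(C)C)C(C)C)cc(O[Si](C(C)C)(C(C)C)C(C)C)c2c(=O)o1 | intermediate
19 | 5-chloro-3-[(1E,3E)-4-[(2S,3S,5S)-3-[(tert-butyldimethylsilyl)oxy]-5-methyloxolan-2-yl]buta-1,3-dien-1-yl]-6,8-bis[(triisopropylsilyl)oxy]-1H-isochromen-1-one | C[C@H]1C[C@H](O[Si](C)(C)C(C)(C)C)[C@H](/C=C/C=C/c2cc3c(Cl)c(O[Si](C(C)C)(C(C)C)C(C)C)cc(O[Si](C(C)C)(C(C)C)C(C)C)c3c(=O)o2)O1 | intermediate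
20 | 5-chloro-6,8-dihydroxy-3-[(1E,3E)-4-[(2S,3S,5S)-3-hydroxy-5-methyloxolan-2-yl]buta-1,3-dien-1-yl]-1H-isochromen-1-one | C[C@H]1C[C@H](O)[C@H](/C=C/C=C/c2cc3c(Cl)c(O)cc(O)c3c(=O)o2)O1 | target

**Step count and risks**

Total step count: 14. Longest linear sequence: 8 steps (steps 1–6, 13, 14; the benzopyranone arm, steps 7–12, 13, 14, is equally long).

Steps most likely to fail:

1. Step 1. The Claisen closure may occur from the wrong carbon onto the tert-butyl ester, or the sequence may stall at the reversible conjugate addition. Fallback, setting out from 1 and returning at 4: the two bonds are made in separate, regiochemically unambiguous events. Compound 1 is acylated with (E)-but-2-enoyl chloride (pyridine, CH2Cl2) to tert-butyl 2-[(E)-but-2-enoyloxy]acetate F1. A Chan rearrangement (LiN(iPr)2, THF, −78 °C; 1,2-shift of the acyl group from oxygen to the glycolate carbon) should give tert-butyl (E)-2-hydroxy-3-oxohex-4-enoate F2. Acid-catalysed conjugate closure of the hydroxyl onto the enone (TsOH, CH2Cl2) then gives 4.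

2. Step 2. The bioreduction may show poor facial selectivity or slow turnover of the tert-butyl ester, or the C5 epimers may be hard to separate. Fallback, setting out from 4 and returning at 5: asymmetric hydrogenation replaces the enzyme and C3 is corrected by inversion. Compound 4 is hydrogenated with RuCl2[(R)-BINAP] (H2, CH2Cl2; Noyori dynamic kinetic resolution, expected to give the 2,3-trans (3R) alcohols). The (5S) diastereomer, tert-butyl (2R,3R,5S)-3-hydroxy-5-methyloxolane-2-carboxylate F3, is separated from its C5 epimer. Mitsunobu esterification (4-nitrobenzoic acid, PPh3, diisopropyl azodicarboxylate) inverts C3 to tert-butyl (2R,3S,5S)-5-methyl-3-[(4-nitrobenzoyl)oxy]oxolane-2-carboxylate F4. Mild methanolysis (K2CO3, MeOH, 0 °C) releases 5.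

3. Step 10. The one-flask acid treatment may fail through incomplete enol lactonisation or degradation of the α-keto acetal. Fallback, setting out from 12 and returning at 17: the formyl group is introduced by allylic oxidation of a C3 methyl group. Compound 12 is lithiated as in step 9 and acylated with N-methoxy-N-methylacetamide to methyl 3-chloro-4,6-bis(methoxymethoxy)-2-(2-oxopropyl)benzoate F5. TFA in CH2Cl2 should give 5-chloro-6,8-dihydroxy-3-methyl-1H-isochromen-1-one F6. Silylation (iPr3SiOTf, 2,6-lutidine) gives 5-chloro-3-methyl-6,8-bis[(triisopropylsilyl)oxy]-1H-isochromen-1-one F7. SeO2 (dioxane, reflux) then oxidises the methyl group to the aldehyde 17.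

**Further compounds**

F1 | step 1 | tert-butyl 2-[(E)-but-2-enoyloxy]acetate | C/C=C/C(=O)OCC(=O)OC(C)(C)C
F2 | step 1 | tert-butyl (E)-2-hydroxy-3-oxohex-4-enoate (racemic) | C/C=C/C(=O)C(O)C(=O)OC(C)(C)C
F3 | step 2 | tert-butyl (2R,3R,5S)-3-hydroxy-5-methyloxolane-2-carboxylate | C[C@H]1C[C@@H](O)[C@H](C(=O)OC(C)(C)C)O1
F4 | step 2 | tert-butyl (2R,3S,5S)-5-methyl-3-[(4-nitrobenzoyl)oxy]oxolane-2-carboxylate | C[C@H]1C[C@H](OC(=O)c2ccc(cc2)[N+](=O)[O-])[C@H](C(=O)OC(C)(C)C)O1
F5 | step 10 | methyl 3-chloro-4,6-bis(methoxymethoxy)-2-(2-oxopropyl)benzoate | CC(=O)Cc1c(Cl)c(OCOC)cc(OCOC)c1C(=O)OC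
F6 | step 10 | 5-chloro-6,8-dihydroxy-3-methyl-1H-isochromen-1-one | Cc1cc2c(Cl)c(O)cc(O)c2c(=O)o1
F7 | step 10 | 5-chloro-3-methyl-6,8-bis[(triisopropylsilyl)oxy]-1H-isochromen-1-one | Cc1cc2c(Cl)c(O[Si](C(C)C)(C(C)C)C(C)C)cc(O[Si](C(C)C)(C(C)C)C(C)C)c2c(=O)o1
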